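The dihydrofuran ring (O1, C2, C3, C3a, C7a) is reached from a 2,2-dimethylchroman. Its O1–C2–C(CH3)2–OH array is the 1,2-transposed form of a 3-hydroxy-2,2-dimethylpyran. Hydrolysis of a (3R)-chroman-3-yl triflate moves O1 from the quaternary carbon to C3 with inversion. In one operation this contracts the ring, fixes C2 as S and frees the tertiary carbinol. The precursor, an 8-acyl-chroman-3-ol, comes from a regiodefined prenal annulation and a manganese-salen epoxidation, for which such chromenes are ideal. The prenyl ether that blocks O4 during annulation is later moved to C5 by asymmetric palladium catalysis. C3a is hydroxylated last, anti to the C2 side chain.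

Key step: step 5

Assumption: the (R,R)-diphosphine in step 6 is assigned from the usual pocket model for stabilised prochiral nucleophiles, and since both ligand enantiomers are commercial the mirror-image ligand is taken if the model points the wrong way; benzofuran locants of the target are used from 13 on and chroman locants for 8 to 12.

Step 1
Reactants: 1 2-methylbenzene-1,3,5-triol; 2 2-methylpropanoyl chloride
Product: 3 2-methyl-1-(2,4,6-trihydroxy-3-methylphenyl)propan-1-one
Conditions: AlCl3 (3.5 equiv), PhNO2/CH2Cl2, 0 to 45 °C; aq. HCl work-up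
Reagents that add atoms: none
Why: Friedel–Crafts acylation; the two free ring positions of 1 are equivalent and the first acyl group deactivates the ring against a second acylation.

Step 2
Reactants: 3 2-methyl-1-(2,4,6-trihydroxy-3-methylphenyl)propan-1-one; 4 3-methylbut-2-en-1-ol
Product: 5 1-[2,6-dihydroxy-3-methyl-4-(3-methylbut-2-enyloxy)phenyl]-2-methylpropan-1-one
Conditions: PPh3, DIAD, THF, 0 °C to rt
Reagents that add atoms: none
Why: The Mitsunobu etherification should take the most acidic hydroxyl, the one para to the acyl group that cannot chelate, and gives O- rather than C-alkylation, so O4 is blocked and the prenyl unit is stored for step 6.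

Step 3
Reactants: 5 1-[2,6-dihydroxy-3-methyl-4-(3-methylbut-2-enyloxy)phenyl]-2-methylpropan-1-one; 6 3-methylbut-2-enal
Product: 8 1-[7-hydroxy-2,2,6-trimethyl-5-(3-methylbut-2-enyloxy)-2H-chromen-8-yl]-2-methylpropan-1-one, via oxatriene 7 (not isolated)
Conditions: ethylenediammonium diacetate (10 mol%), toluene, 90 °C
Reagents that add atoms: none
Why: Knoevenagel-type condensation at the only free ring carbon gives oxatriene 7, whose oxa-6π electrocyclisation can use only the hydroxyl next to the acyl-bearing carbon because O4 is etherified, so the pyran oxygen is placed unambiguously.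

Step 4
Reactants: 8 1-[7-hydroxy-2,2,6-trimethyl-5-(3-methylbut-2-enyloxy)-2H-chromen-8-yl]-2-methylpropan-1-one
Product: 10 1-[(3R)-3,7-dihydroxy-2,2,6-trimethyl-5-(3-methylbut-2-enyloxy)-3,4-dihydro-2H-chromen-8-yl]-2-methylpropan-1-one, via epoxide 9 (not isolated)
Conditions: (R,R)-[N,N'-bis(3,5-di-tert-butylsalicylidene)-1,2-cyclohexanediaminato]MnCl (5 mol%), 4-phenylpyridine N-oxide (20 mol%), PhIO, CH2Cl2, 0 °C; then Et3SiH, CF3CO2H, −78 to −40 °C
Reagents that add atoms: iodosylbenzene O=Ic1ccccc1
Why: The Jacobsen–Katsuki epoxidation, for which conjugated cis-2,2-dimethylchromenes are the best substrate class and which should spare the isolated prenyl alkene, sets C3 as R with the (R,R)-catalyst, and ionic hydrogenation then removes only the benzylic C4–O bond through a strongly stabilised cation, so C3 is not touched.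

Step 5
Reactants: 10 1-[(3R)-3,7-dihydroxy-2,2,6-trimethyl-5-(3-methylbut-2-enyloxy)-3,4-dihydro-2H-chromen-8-yl]-2-methylpropan-1-one
Product: 13 1-[(2S)-6-hydroxy-2-(2-hydroxypropan-2-yl)-5-methyl-4-(3-methylbut-2-enyloxy)-2,3-dihydro-1-benzofuran-7-yl]-2-methylpropan-1-one, via triflate 11 (not isolated), via oxiranium triflate 12 (not isolated)
Conditions: Tf2O (1.1 equiv), 2,6-lutidine (3 equiv), CH2Cl2, −78 °C; then acetone/H2O, −78 to 20 °C
Reagents that add atoms: trifluoromethanesulfonic anhydride O=S(=O)(OS(=O)(=O)C(F)(F)F)C(F)(F)F; water O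
Why: Triflation with a hindered base takes the neutral secondary alcohol while the phenol stays locked in its hydrogen bond to the acyl oxygen; in the half-chair with equatorial triflate the C3–OTf bond is antiperiplanar to C2–O1, so a lone pair of O1 expels triflate from the rear to give the bridged ion 12, and water opens 12 at its tertiary carbon. The closest known reaction type is the ring contraction of pyranosyl 2-triflates and of 3-sulfonyloxy-2,2-dimethylchromans by participation of the ring oxygen. The new O1–C bond closes the three-membered ring of 12 (3-exo-tet) and at the same time the final five-membered ring O1–C2–C3–C3a–C7a (5-exo-tet), and the six-membered ring disappears when the O1–C(CH3)2 bond breaks. The only stereocentre involved is inverted once, so (3R) in 10 becomes (2S) in 13 and the enantiomeric purity set in step 4 is carried over. The step needs O1 migration to win over methyl migration, aryl bridging and elimination: the lone pair is the better neighbouring group, the charge ends on a tertiary carbon, and the fused arene cannot turn its pi face toward C3. It also needs water to attack the tertiary and not the secondary carbon of 12, which the greater cationic character of the tertiary carbon secures.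

Step 6
Reactants: 13 1-[(2S)-6-hydroxy-2-(2-hydroxypropan-2-yl)-5-methyl-4-(3-methylbut-2-enyloxy)-2,3-dihydro-1-benzofuran-7-yl]-2-methylpropan-1-one
Product: 14 (2S,5S)-6-hydroxy-2-(2-hydroxypropan-2-yl)-5-methyl-5-(3-methylbut-2-enyl)-7-(2-methylpropanoyl)-3,5-dihydro-1-benzofuran-4(2H)-one
Conditions: Pd2(dba)3·CHCl3 (2.5 mol%), (1R,2R)-N,N'-bis[2-(diphenylphosphino)benzoyl]cyclohexane-1,2-diamine (7.5 mol%), degassed toluene, 40 °C
Reagents that add atoms: none
Why: Tsuji–Trost ionisation of the aryl prenyl ether by zerovalent palladium and recombination of the prenyl cation, at its unsubstituted terminus, with C5, the carbon flanked by both oxygen-bearing carbons, is an asymmetric allylic dearomatisation in which the chiral diphosphine pocket, not the remote C2 centre, selects the ring face and sets C5 as S.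

Step 7
Reactants: 14 (2S,5S)-6-hydroxy-2-(2-hydroxypropan-2-yl)-5-methyl-5-(3-methylbut-2-enyl)-7-(2-methylpropanoyl)-3,5-dihydro-1-benzofuran-4(2H)-one
Product: 15 (2S,3aR,5S)-3a-hydroxy-2-(2-hydroxypropan-2-yl)-5-methyl-5-(3-methylbut-2-enyl)-7-(2-methylpropanoyl)-3,3a-dihydro-1-benzofuran-4,6(2H,5H)-dione
Conditions: 2-(benzenesulfonyl)-3-phenyloxaziridine (1.2 equiv), DBU (20 mol%), THF, −40 to 0 °C
Reagents that add atoms: 2-(benzenesulfonyl)-3-phenyloxaziridine O=S(=O)(N1OC1c1ccccc1)c1ccccc1
Why: Oxaziridine hydroxylation of the extended enolate should deliver oxygen to C3a, the alkyl-bearing vinylogous terminus (the site oxidised when hop deoxy-alpha-acids become alpha-acids), from the face opposite the bulky C2 hydroxyisopropyl group, which gives 3aR, and the reagent does not epoxidise the prenyl alkene.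

Compound list
1 | 2-methylbenzene-1,3,5-triol | Cc1c(O)cc(O)cc1O | starting material
2 | 2-methylpropanoyl chloride | CC(C)C(=O)Cl | starting material
3 | 2-methyl-1-(2,4,6-trihydroxy-3-methylphenyl)propan-1-one | CC(C)C(=O)c1c(O)cc(O)c(C)c1O | intermediate
4 | 3-methylbut-2-en-1-ol | CC(C)=CCO | starting material
5 | 1-[2,6-dihydroxy-3-methyl-4-(3-methylbut-2-enyloxy)phenyl]-2-methylpropan-1-one | CC(C)C(=O)c1c(O)cc(OCC=C(C)C)c(C)c1O | intermediate
6 | 3-methylbut-2-enal | CC(C)=CC=O | starting material
7 | 3-hydroxy-4-methyl-6-(3-methylbut-2-enylidene)-5-(3-methylbut-2-enyloxy)-2-(2-methylpropanoyl)cyclohexa-2,4-dien-1-one (oxatriene, not isolated) | CC(C)C(=O)C1=C(O)C(C)=C(OCC=C(C)C)C(=CC=C(C)C)C1=O | intermediate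
8 | 1-[7-hydroxy-2,2,6-trimethyl-5-(3-methylbut-2-enyloxy)-2H-chromen-8-yl]-2-methylpropan-1-one | CC(C)C(=O)c1c(O)c(C)c(OCC=C(C)C)c2C=CC(C)(C)Oc12 | intermediate
9 | 1-[(3R,4R)-3,4-epoxy-7-hydroxy-2,2,6-trimethyl-5-(3-methylbut-2-enyloxy)-3,4-dihydro-2H-chromen-8-yl]-2-methylpropan-1-one (not isolated) | CC(C)C(=O)c1c(O)c(C)c(OCC=C(C)C)c2[C@H]3O[C@H]3C(C)(C)Oc12 | intermediate
10 | 1-[(3R)-3,7-dihydroxy-2,2,6-trimethyl-5-(3-methylbut-2-enyloxy)-3,4-dihydro-2H-chromen-8-yl]-2-methylpropan-1-one | CC(C)C(=O)c1c(O)c(C)c(OCC=C(C)C)c2C[C@@H](O)C(C)(C)Oc12 | intermediate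
11 | (3R)-7-hydroxy-2,2,6-trimethyl-5-(3-methylbut-2-enyloxy)-8-(2-methylpropanoyl)-3,4-dihydro-2H-chromen-3-yl trifluoromethanesulfonate (not isolated) | CC(C)C(=O)c1c(O)c(C)c(OCC=C(C)C)c2C[C@@H](OS(=O)(=O)C(F)(F)F)C(C)(C)Oc12 | intermediate
12 | O1-bridged oxiranium triflate, O1 bonded to C2, C3 and C8a of the former chroman (not isolated) | CC(C)C(=O)c1c(O)c(C)c(OCC=C(C)C)c2C[C@@H]3[O+](c12)C3(C)C.[O-]S(=O)(=O)C(F)(F)F | intermediate
13 | 1-[(2S)-6-hydroxy-2-(2-hydroxypropan-2-yl)-5-methyl-4-(3-methylbut-2-enyloxy)-2,3-dihydro-1-benzofuran-7-yl]-2-methylpropan-1-one | CC(C)C(=O)c1c(O)c(C)c(OCC=C(C)C)c2C[C@@H](C(C)(C)O)Oc12 | intermediate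
14 | (2S,5S)-6-hydroxy-2-(2-hydroxypropan-2-yl)-5-methyl-5-(3-methylbut-2-enyl)-7-(2-methylpropanoyl)-3,5-dihydro-1-benzofuran-4(2H)-one | CC(C)=CC[C@@]1(C)C(O)=C(C(=O)C(C)C)C2=C(C[C@@H](C(C)(C)O)O2)C1=O | intermediate
15 | (2S,3aR,5S)-3a-hydroxy-2-(2-hydroxypropan-2-yl)-5-methyl-5-(3-methylbut-2-enyl)-7-(2-methylpropanoyl)-3,3a-dihydro-1-benzofuran-4,6(2H,5H)-dione | CC(C)=CC[C@@]1(C)C(=O)C(C(=O)C(C)C)=C2O[C@H](C(C)(C)O)C[C@]2(O)C1=O | target

Total step count: 7. Longest linear sequence: 7 steps (from 1 to 15).

Steps most likely to fail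

Step 6.
- **What may go wrong:** the prenyl cation may recombine at C3a or at oxygen instead of C5. The prenyl unit may be lost by beta-hydride elimination. Discrimination between the two ring faces may be poor.
- **Fallback:** it sets out from 13 and replaces the catalytic migration by cleavage and classical alkylative dearomatisation.
  - The ether is cleaved with Pd(PPh3)4 and morpholine as prenyl scavenger to the free 4,6-diphenol F1.
  - F1 is C-prenylated with prenyl bromide under liquid–liquid phase transfer (N-benzylcinchonidinium chloride, aq. KOH, toluene, 0 °C), the standard way to quaternise acylphloroglucinols.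
  - Because C2 is already fixed, the unwanted (5R)-epimer F2 is a diastereomer and is removed by chromatography.
  - The sequence comes back to the route at 14.

Step 7.
- **What may go wrong:** facial selection may be insufficient, because the C5 prenyl group lies on the face that has to be attacked. Oxygen may also be transferred to C7.
- **Fallback:** it sets out from 14 and enlarges the shielding group by a protecting-group detour.
  - TBSOTf and 2,6-lutidine give the bis-silylated enol ether F3.
  - The labile enol silyl group of F3 is hydrolysed on aqueous work-up, leaving the tertiary silyl ether F4.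
  - Hydroxylation of F4 with the same oxaziridine, now opposite a much larger C2 substituent, gives the silylated alpha-ketol F5.
  - HF·pyridine in MeCN removes the silyl group, and the sequence comes back to the route at 15.

Step 5.
- **What may go wrong:** the contracted tertiary cation may lose a proton faster than it is hydrated. The conformer with axial triflate may shift a methyl group.
- **Fallback:** it sets out from 10 and makes proton loss the intended ending.
  - The triflate is formed with Tf2O and 2,6-di-tert-butyl-4-methylpyridine in dry CH2Cl2 and warmed without water. The same O1 shift then ends in the isopropenyl dihydrobenzofuran F6.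
  - A Mukaiyama hydration (Mn(dpm)3 10 mol%, PhSiH3, O2, iPrOH, 0 °C) adds water in the Markovnikov sense to the 1,1-disubstituted alkene. That alkene reacts faster than the trisubstituted alkene of the prenyl ether.
  - The sequence comes back to the route at 13.

Further compounds
F1 | step 6 | 1-[(2S)-4,6-dihydroxy-2-(2-hydroxypropan-2-yl)-5-methyl-2,3-dihydro-1-benzofuran-7-yl]-2-methylpropan-1-one | CC(C)C(=O)c1c(O)c(C)c(O)c2C[C@@H](C(C)(C)O)Oc12
F2 | step 6 | (2S,5R)-6-hydroxy-2-(2-hydroxypropan-2-yl)-5-methyl-5-(3-methylbut-2-enyl)-7-(2-methylpropanoyl)-3,5-dihydro-1-benzofuran-4(2H)-one | CC(C)=CC[C@]1(C)C(O)=C(C(=O)C(C)C)C2=C(C[C@@H](C(C)(C)O)O2)C1=O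
F3 | step 7 | bis(tert-butyldimethylsilyl) derivative of 14 (enol oxygen at C6 and tertiary oxygen) | CC(C)=CC[C@@]1(C)C(O[Si](C)(C)C(C)(C)C)=C(C(=O)C(C)C)C2=C(C[C@@H](C(C)(C)O[Si](C)(C)C(C)(C)C)O2)C1=O
F4 | step 7 | tert-butyldimethylsilyl ether of 14 at the tertiary oxygen | CC(C)=CC[C@@]1(C)C(O)=C(C(=O)C(C)C)C2=C(C[C@@H](C(C)(C)O[Si](C)(C)C(C)(C)C)O2)C1=O
F5 | step 7 | tert-butyldimethylsilyl ether of 15 at the side-chain tertiary oxygen | CC(C)=CC[C@@]1(C)C(=O)C(C(=O)C(C)C)=C2O[C@H](C(C)(C)O[Si](C)(C)C(C)(C)C)C[C@]2(O)C1=O
F6 | step 5 | 1-[(2S)-6-hydroxy-5-methyl-4-(3-methylbut-2-enyloxy)-2-(prop-1-en-2-yl)-2,3-dihydro-1-benzofuran-7-yl]-2-methylpropan-1-one | CC(C)C(=O)c1c(O)c(C)c(OCC=C(C)C)c2C[C@@H](C(C)=C)Oc12
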